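**Plan**

1. Retrosynthesis: rem<br>ove the C8 tiglate; cut C7–C8 to give a C7 iodide and a C8 aldehyde; open the lactone to a 2,3-allenoate (the C6–O bond and C7–I both come from iodolactonization); then cut C11–C12 (CO), C1–C10 (crotyl unit) and C6–C7 (acetylide), which leaves the epoxide of nerol.
2. Enabling feature: C7 is the β-carbon of the butenolide (ring O–C6–C7=C11–C12) and C8 is a carbinol attached to it, so C7–C8 is the bond of an allylic alcohol. C7 can therefore carry iodide (a β-iodoenoate) and C8 can be a formyl group, the pair needed for a Nozaki–Hiyama–Kishi closure of the ten-membered carbocycle. The cis C4–C5 epoxide and the flat lactone pre-bend the chain.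
3. Forward order: nerol → C4–C5 epoxide → C6 alkynyl carbinol → C1 aldehyde → C1/C10 crotylation → C8 alcohol → allenoate → iodobutenolide (lactone ring) → ten-membered ring → tiglate.
4. Stereochemistry: C4/C5 from Sharpless epoxidation; C6 from Noyori transfer hydrogenation, relayed through the allene axis (anti SN2' carbonylation, then anti iodolactonization, net inversion); C1/C10 from an (S,S)-tartrate (E)-crotylboronate (anti); C8 from the ring closure under substrate control; the tiglate geometry comes with the acid chloride.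

Key step: step 15

Remark: locants follow germacranolide numbering (C1 CH–OAc; C4/C5 epoxide, methyl on C4; C6 lactone CH–O; C7=C11; C8 CH–O-tigloyl; C10 CH–CH3; C12 C=O; C13 CH2OAc).
Remark: the (S,S)-diisopropyl tartrate (E)-crotylboronate is taken as a stock reagent, made from trans-2-butene, triisopropyl borate and D-(−)-diisopropyl tartrate; its preparation is not counted.

**Route**

Step 1
Reactants: 1 nerol
Product: 2 (2S,3R)-2,3-epoxynerol
Conditions: Ti(OiPr)4 (cat.), L-(+)-diethyl tartrate (cat.), t-BuOOH, 4 Å MS, CH2Cl2, −20 °C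
Reagents that add atoms: tert-butyl hydroperoxide, CC(C)(C)OO
Why: Sharpless asymmetric epoxidation: the titanium tartrate binds the allylic hydroxyl and delivers oxygen to one face of the (Z)-C4=C5 bond only, which sets C4 (R) and C5 (S) with the cis relation of C3 and C6 and leaves the remote trisubstituted olefin untouched.

Step 2
Reactants: 2 (2S,3R)-2,3-epoxynerol
Product: 3 (2R,3R)-3-methyl-3-(4-methylpent-3-en-1-yl)oxirane-2-carbaldehyde
Conditions: Dess–Martin periodinane, pyridine, CH2Cl2, 0 °C → rt
Reagents that add atoms: none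
Why: Dess–Martin oxidation of a primary 2,3-epoxy alcohol stops at the aldehyde under buffered conditions that neither open the epoxide nor epimerize C5.

Step 3
Reactants: 3 epoxy aldehyde; 4 tert-butyldimethyl(prop-2-yn-1-yloxy)silane
Product: 6 propargylic alcohol (both C6 epimers), via lithium acetylide 5 (not isolated)
Conditions: 4, n-BuLi, THF, −78 °C; then 3, −78 °C; H2O
Reagents that add atoms: none
Why: 1,2-addition of a lithium acetylide to the aldehyde joins C6 to C7 (and brings C11 and C13), and the epimer ratio at C6 is of no consequence because C6 becomes a ketone in step 4.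

Step 4
Reactants: 6 propargylic alcohol (both C6 epimers)
Product: 7 epoxy ynone
Conditions: Dess–Martin periodinane, pyridine, CH2Cl2, 0 °C
Reagents that add atoms: none
Why: Dess–Martin oxidation of a propargylic alcohol to the ynone is fast and neutral, so the epoxide next to the new carbonyl and the silyl ether survive.

Step 5
Reactants: 7 epoxy ynone
Product: 8 (6R)-propargylic alcohol
Conditions: Ru[(S,S)-TsDPEN](p-cymene) (amido complex, cat., no added base), i-PrOH, rt
Reagents that add atoms: none
Why: Noyori asymmetric transfer hydrogenation of an ynone is reagent-controlled, the alkynyl group taking the place of the aryl group of the usual model, so the (S,S) catalyst should give the (6R) carbinol whatever the preference of the neighbouring epoxide.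

Step 6
Reactants: 8 (6R)-propargylic alcohol
Product: 9 propargylic methyl carbonate
Conditions: ClCO2Me, pyridine, DMAP (cat.), CH2Cl2, 0 °C
Reagents that add atoms: methyl chloroformate, COC(Cl)=O
Why: O-acylation with a chloroformate retains C6 and gives a group that protects the oxygen through steps 7–10 and is the leaving group of the carbonylation in step 11.

Step 7
Reactants: 9 propargylic methyl carbonate
Product: 11 C1 aldehyde, via secondary ozonide 10 (not isolated)
Conditions: O3 (one equivalent), CH2Cl2, −78 °C; then PPh3, −78 °C → rt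
Reagents that add atoms: ozone, [O-][O+]=O
Why: Ozonolysis with reductive work-up: the electron-rich trisubstituted olefin adds ozone far faster than the electron-poor internal alkyne, so only the C1=CMe2 bond is cleaved.

Step 8
Reactants: 11 C1 aldehyde
Product: 12 anti homoallylic alcohol (1S,10R)
Conditions: (S,S)-diisopropyl tartrate (E)-crotylboronate, 4 Å MS, toluene, −78 °C; aq. NaHCO3
Reagents that add atoms: (S,S)-diisopropyl tartrate (E)-crotylboronate, C/C=C/CB1O[C@H](C(=O)OC(C)C)[C@@H](C(=O)OC(C)C)O1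
Why: Roush-type crotylboration through a closed chair transition state: the E geometry of the boronate gives the anti C1/C10 relation and the (S,S)-tartrate directs the crotyl group to the Re face of the formyl group, which should set C1 (S) and C10 (R) without a Lewis acid that could open the epoxide.

Step 9
Reactants: 12 anti homoallylic alcohol
Product: 13 C1 acetate
Conditions: Ac2O, pyridine, DMAP (cat.), CH2Cl2, rt
Reagents that add atoms: acetic anhydride, CC(=O)OC(C)=O
Why: Standard acetylation of the only free hydroxyl installs the C1 acetate of the target with retention.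

Step 10
Reactants: 13 C1 acetate
Product: 15 C8 primary alcohol, via B-alkyl-9-BBN adduct 14 (not isolated)
Conditions: 9-BBN dimer, THF, 0 °C → rt; then aq. NaOAc, 30% H2O2, 0 °C → rt
Reagents that add atoms: 9-borabicyclo[3.3.1]nonane, B1C2CCCC1CCC2 (its atoms stay only in 14); hydrogen peroxide, OO
Why: Hydroboration–oxidation: 9-BBN adds to the monosubstituted olefin at its terminus much faster than to the hindered internal alkyne, and the acetate-buffered oxidation spares the acetate and the carbonate.

Step 11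
Reactants: 15 C8 primary alcohol
Product: 16 (aR)-2,3-allenoate
Conditions: Pd(PPh3)4 (cat.), CO (1 atm), MeOH/THF, rt → 40 °C
Reagents that add atoms: carbon monoxide, [C-]#[O+]
Why: Tsuji-type carbonylation of a propargylic carbonate: zerovalent palladium ionizes the C6–O bond by anti SN2' attack at C11, CO inserts with retention and the methoxide released from the carbonate completes the ester, so the (6R) center is relayed into the (aR) allene axis.

Step 12
Reactants: 16 (aR)-2,3-allenoate
Product: 17 β-iodobutenolide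
Conditions: I2, NaHCO3, MeCN/H2O, 0 °C → rt
Reagents that add atoms: iodine, II
Why: Iodolactonization of a 2,3-allenoate: iodine activates the C6=C7 bond on the face away from the ester, the ester carbonyl oxygen attacks C6 on its own side and the methyl group is lost, so the axis is relayed back to C6 (net inversion of the carbinol of 8, giving the lactone configuration of the target) and C7 receives the iodide needed in step 15.

Step 13
Reactants: 17 β-iodobutenolide
Product: 18 C8 aldehyde
Conditions: Dess–Martin periodinane, pyridine, CH2Cl2, 0 °C → rt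
Reagents that add atoms: none
Why: Dess–Martin oxidation converts the single free primary alcohol into the aldehyde under neutral conditions that spare the iodobutenolide and the epoxide, and C10 is not α to the new carbonyl.

Step 14
Reactants: 18 C8 aldehyde
Product: 20 diacetate iodo-aldehyde, via hydroxymethyl iodobutenolide 19 (not isolated)
Conditions: HF·pyridine, pyridine, THF, 0 °C; aq. NaHCO3 wash; crude 19: Ac2O, pyridine, DMAP (cat.), CH2Cl2, 0 °C
Reagents that add atoms: acetic anhydride, CC(=O)OC(C)=O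
Why: Buffered fluoride desilylation followed by acetylation exchanges the C13 silyl ether for the C13 acetate of the target, and the non-basic fluoride source avoids deprotonation at C6 of the lactone.

Step 15
Reactants: 20 diacetate iodo-aldehyde
Product: 21 ten-membered (8S)-allylic alcohol
Conditions: CrCl2 (8 equiv), NiCl2 (0.1 equiv), DMSO/THF, rt, syringe-pump addition of 20 (final 2 mM)
Reagents that add atoms: none
Why: CrCl2 reduces NiCl2 to zerovalent nickel, which inserts into the C7–I bond of the β-iodobutenolide; transmetalation gives an alkenyl species of trivalent chromium that adds to the C8 formyl group and stays as a chromium alkoxide until work-up. The closest known reaction type is the Nozaki–Hiyama–Kishi macrocyclization of an alkenyl iodide onto an aldehyde, which is precedented for β-iodoenoates and for medium carbocycles. The ten-membered carbocycle closes in the 10-exo-trig mode (C8=O lies outside the ring being formed); the lactone ring is already in place. C8 is the only new stereocenter and is set by the substrate: chromium is expected to bridge the C8 oxygen and the C13 acetate carbonyl, which holds that oxygen in the lactone plane on the C13 side, and the C9–C10 tether must leave C8 on the face of the lactone that carries C5, which together point to the (8S) alcohol. The step needs chemoselectivity for the aldehyde over lactone, acetates and epoxide, secured by the low basicity of organochromium reagents, and it needs ring closure to outrun dimerization and protodeiodination, for which high dilution, the cis C4–C5 epoxide and the rigid C5–C6–C7 corner of the lactone bend the chain.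

Step 16
Reactants: 21 ten-membered (8S)-allylic alcohol
Product: 22 CNP0287840.1
Conditions: (E)-2-methylbut-2-enoyl chloride, pyridine, DMAP (cat.), CH2Cl2, 0 °C → rt
Reagents that add atoms: tigloyl chloride, C/C=C(\C)C(Cl)=O
Why: O-acylation of the C8 hydroxyl with the acid chloride retains C8, and the E geometry of the tiglate is the thermodynamically favoured one, so it should not isomerize.

**Compound list**

1 | nerol, (2Z)-3,7-dimethylocta-2,6-dien-1-ol | CC(C)=CCC/C(C)=C\CO | starting material
2 | (2S,3R)-2,3-epoxynerol, [(2S,3R)-3-methyl-3-(4-methylpent-3-en-1-yl)oxiran-2-yl]methanol | CC(C)=CCC[C@@]1(C)O[C@H]1CO | intermediate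
3 | (2R,3R)-3-methyl-3-(4-methylpent-3-en-1-yl)oxirane-2-carbaldehyde | CC(C)=CCC[C@@]1(C)O[C@H]1C=O | intermediate
4 | tert-butyldimethyl(prop-2-yn-1-yloxy)silane | C#CCO[Si](C)(C)C(C)(C)C | starting material
5 | lithium acetylide of 4 | [Li]C#CCO[Si](C)(C)C(C)(C)C | intermediate
6 | 4-[(tert-butyldimethylsilyl)oxy]-1-[(2S,3R)-3-methyl-3-(4-methylpent-3-en-1-yl)oxiran-2-yl]but-2-yn-1-ol, both carbinol (C6) epimers | CC(C)=CCC[C@@]1(C)O[C@H]1C(O)C#CCO[Si](C)(C)C(C)(C)C | intermediate
7 | 4-[(tert-butyldimethylsilyl)oxy]-1-[(2R,3R)-3-methyl-3-(4-methylpent-3-en-1-yl)oxiran-2-yl]but-2-yn-1-one | CC(C)=CCC[C@@]1(C)O[C@H]1C(=O)C#CCO[Si](C)(C)C(C)(C)C | intermediate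
8 | (1R)-4-[(tert-butyldimethylsilyl)oxy]-1-[(2S,3R)-3-methyl-3-(4-methylpent-3-en-1-yl)oxiran-2-yl]but-2-yn-1-ol (C6 is R) | CC(C)=CCC[C@@]1(C)O[C@H]1[C@H](O)C#CCO[Si](C)(C)C(C)(C)C | intermediate
9 | (1R)-4-[(tert-butyldimethylsilyl)oxy]-1-[(2S,3R)-3-methyl-3-(4-methylpent-3-en-1-yl)oxiran-2-yl]but-2-yn-1-yl methyl carbonate | CC(C)=CCC[C@@]1(C)O[C@H]1[C@H](OC(=O)OC)C#CCO[Si](C)(C)C(C)(C)C | intermediate
10 | secondary ozonide of 9 (5,5-dimethyl-1,2,4-trioxolan-3-yl end group, both epimers at the trioxolane CH) | CC1(C)OOC(CC[C@@]2(C)O[C@H]2[C@H](OC(=O)OC)C#CCO[Si](C)(C)C(C)(C)C)O1 | intermediate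
11 | (1R)-4-[(tert-butyldimethylsilyl)oxy]-1-[(2S,3R)-3-methyl-3-(3-oxopropyl)oxiran-2-yl]but-2-yn-1-yl methyl carbonate | O=CCC[C@@]1(C)O[C@H]1[C@H](OC(=O)OC)C#CCO[Si](C)(C)C(C)(C)C | intermediate
12 | (1R)-4-[(tert-butyldimethylsilyl)oxy]-1-[(2S,3R)-3-[(3S,4R)-3-hydroxy-4-methylhex-5-en-1-yl]-3-methyloxiran-2-yl]but-2-yn-1-yl methyl carbonate | C=C[C@@H](C)[C@@H](O)CC[C@@]1(C)O[C@H]1[C@H](OC(=O)OC)C#CCO[Si](C)(C)C(C)(C)C | intermediate
13 | (1R)-1-[(2S,3R)-3-[(3S,4R)-3-acetoxy-4-methylhex-5-en-1-yl]-3-methyloxiran-2-yl]-4-[(tert-butyldimethylsilyl)oxy]but-2-yn-1-yl methyl carbonate | C=C[C@@H](C)[C@@H](OC(C)=O)CC[C@@]1(C)O[C@H]1[C@H](OC(=O)OC)C#CCO[Si](C)(C)C(C)(C)C | intermediate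
14 | B-alkyl-9-borabicyclo[3.3.1]nonane adduct of 13 (boron on C8) | C1CCC2CCCC1B2CC[C@@H](C)[C@@H](OC(C)=O)CC[C@@]1(C)O[C@H]1[C@H](OC(=O)OC)C#CCO[Si](C)(C)C(C)(C)C | intermediate
15 | (1R)-1-[(2S,3R)-3-[(3S,4R)-3-acetoxy-6-hydroxy-4-methylhexyl]-3-methyloxiran-2-yl]-4-[(tert-butyldimethylsilyl)oxy]but-2-yn-1-yl methyl carbonate | OCC[C@@H](C)[C@@H](OC(C)=O)CC[C@@]1(C)O[C@H]1[C@H](OC(=O)OC)C#CCO[Si](C)(C)C(C)(C)C | intermediate
16 | methyl (aR)-4-[(2S,3R)-3-[(3S,4R)-3-acetoxy-6-hydroxy-4-methylhexyl]-3-methyloxiran-2-yl]-2-{[(tert-butyldimethylsilyl)oxy]methyl}buta-2,3-dienoate | OCC[C@@H](C)[C@@H](OC(C)=O)CC[C@@]1(C)O[C@H]1C([H])=[C@]=C(CO[Si](C)(C)C(C)(C)C)C(=O)OC | intermediate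
17 | (5R)-5-[(2S,3R)-3-[(3S,4R)-3-acetoxy-6-hydroxy-4-methylhexyl]-3-methyloxiran-2-yl]-3-{[(tert-butyldimethylsilyl)oxy]methyl}-4-iodofuran-2(5H)-one | OCC[C@@H](C)[C@@H](OC(C)=O)CC[C@@]1(C)O[C@H]1[C@H]2OC(=O)C(CO[Si](C)(C)C(C)(C)C)=C2I | intermediate
18 | (5R)-5-[(2S,3R)-3-[(3S,4R)-3-acetoxy-4-methyl-6-oxohexyl]-3-methyloxiran-2-yl]-3-{[(tert-butyldimethylsilyl)oxy]methyl}-4-iodofuran-2(5H)-one | O=CC[C@@H](C)[C@@H](OC(C)=O)CC[C@@]1(C)O[C@H]1[C@H]2OC(=O)C(CO[Si](C)(C)C(C)(C)C)=C2I | intermediate
19 | (5R)-5-[(2S,3R)-3-[(3S,4R)-3-acetoxy-4-methyl-6-oxohexyl]-3-methyloxiran-2-yl]-3-(hydroxymethyl)-4-iodofuran-2(5H)-one | O=CC[C@@H](C)[C@@H](OC(C)=O)CC[C@@]1(C)O[C@H]1[C@H]2OC(=O)C(CO)=C2I | intermediate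
20 | (5R)-5-[(2S,3R)-3-[(3S,4R)-3-acetoxy-4-methyl-6-oxohexyl]-3-methyloxiran-2-yl]-3-(acetoxymethyl)-4-iodofuran-2(5H)-one | O=CC[C@@H](C)[C@@H](OC(C)=O)CC[C@@]1(C)O[C@H]1[C@H]2OC(=O)C(COC(C)=O)=C2I | intermediate
21 | (1S,4R,5S,6S,8S,10R)-1,13-diacetoxy-4,5-epoxy-8-hydroxygermacr-7(11)-en-12,6-olide | O[C@H]1C[C@@H](C)[C@@H](OC(C)=O)CC[C@@]2(C)O[C@H]2[C@H]2OC(=O)C(COC(C)=O)=C12 | intermediate
22 | CNP0287840.1, (1S,4R,5S,6S,8S,10R)-1,13-diacetoxy-4,5-epoxy-8-[(E)-2-methylbut-2-enoyloxy]germacr-7(11)-en-12,6-olide | C/C=C(\C)C(=O)O[C@H]1C[C@@H](C)[C@@H](OC(C)=O)CC[C@@]2(C)O[C@H]2[C@H]2OC(=O)C(COC(C)=O)=C12 | target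

**Step count and risks**

Total step count: 16. Longest linear sequence: 16 steps, from nerol (1).

Steps most likely to fail:

Step 15. The formyl group may be attacked on the other face, or with little preference, because C8 is set only by the conformation of the closing chain. The fallback sets out from 20: the same ring closure then gives mainly the (8R) epimer of 21 F1. F1 is esterified with tiglic acid under Mitsunobu conditions (PPh3, DIAD, toluene, 0 °C), which displaces the activated C8 oxygen with inversion and gives 22 directly, so the route is rejoined at 22. An SN2' escape is unlikely because C11 is fully substituted.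

Step 11. The carbonate ionizes only on warming, and at that temperature the allenylpalladium intermediate can lose its axial configuration, which would scramble C6 in step 12; the free C8 hydroxyl adds a second nucleophile. The fallback builds the lactone ring first, on the simple alcohol 8, whose mesylate ionizes in the cold. Alcohol 8 is mesylated (MsCl, Et3N, CH2Cl2, −40 °C) to the propargylic mesylate F2. Carbonylation (Pd(PPh3)4, CO, MeOH/THF, −20 → 0 °C) gives the (aR)-allenoate F3, and iodolactonization (I2, NaHCO3, MeCN/H2O) gives the iodobutenolide F4. Ozonolysis (O3, then PPh3) then gives the C1 aldehyde F5, the (S,S)-crotylboronate of step 8 gives the homoallylic alcohol F6, and Ac2O/pyridine gives the acetate F7. Hydroboration with 9-BBN and acetate-buffered H2O2 comes back to the route at 17.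

Step 16. Acylation of the hindered C8 hydroxyl may be slower than transfer of the neighbouring C13 acetyl group to O8 (C8 and C13 are cis on C7=C11), or slower than base-induced opening of the epoxide through the acidic C6–H of the lactone. The fallback keeps C13 as its silyl ether until the end and sets out from 18. The ring closure of step 15 applied to 18 gives the C13 silyl ether of the macrocyclic alcohol F8. Tigloyl chloride/pyridine gives its tiglate F9, HF·pyridine frees the C13 alcohol F10, and Ac2O/pyridine returns to the route at 22.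

**Further compounds**

F1 | step 15 | (8R) epimer of 21 | O[C@@H]1C[C@@H](C)[C@@H](OC(C)=O)CC[C@@]2(C)O[C@H]2[C@H]2OC(=O)C(COC(C)=O)=C12
F2 | step 11 | methanesulfonate of 8 | CC(C)=CCC[C@@]1(C)O[C@H]1[C@H](OS(C)(=O)=O)C#CCO[Si](C)(C)C(C)(C)C
F3 | step 11 | methyl (aR)-2-{[(tert-butyldimethylsilyl)oxy]methyl}-4-[(2S,3R)-3-methyl-3-(4-methylpent-3-en-1-yl)oxiran-2-yl]buta-2,3-dienoate | CC(C)=CCC[C@@]1(C)O[C@H]1C([H])=[C@]=C(CO[Si](C)(C)C(C)(C)C)C(=O)OC
F4 | step 11 | (5R)-3-{[(tert-butyldimethylsilyl)oxy]methyl}-4-iodo-5-[(2S,3R)-3-methyl-3-(4-methylpent-3-en-1-yl)oxiran-2-yl]furan-2(5H)-one | CC(C)=CCC[C@@]1(C)O[C@H]1[C@H]2OC(=O)C(CO[Si](C)(C)C(C)(C)C)=C2I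
F5 | step 11 | (5R)-3-{[(tert-butyldimethylsilyl)oxy]methyl}-4-iodo-5-[(2S,3R)-3-methyl-3-(3-oxopropyl)oxiran-2-yl]furan-2(5H)-one | O=CCC[C@@]1(C)O[C@H]1[C@H]2OC(=O)C(CO[Si](C)(C)C(C)(C)C)=C2I
F6 | step 11 | (5R)-3-{[(tert-butyldimethylsilyl)oxy]methyl}-5-[(2S,3R)-3-[(3S,4R)-3-hydroxy-4-methylhex-5-en-1-yl]-3-methyloxiran-2-yl]-4-iodofuran-2(5H)-one | C=C[C@@H](C)[C@@H](O)CC[C@@]1(C)O[C@H]1[C@H]2OC(=O)C(CO[Si](C)(C)C(C)(C)C)=C2I
F7 | step 11 | (5R)-5-[(2S,3R)-3-[(3S,4R)-3-acetoxy-4-methylhex-5-en-1-yl]-3-methyloxiran-2-yl]-3-{[(tert-butyldimethylsilyl)oxy]methyl}-4-iodofuran-2(5H)-one | C=C[C@@H](C)[C@@H](OC(C)=O)CC[C@@]1(C)O[C@H]1[C@H]2OC(=O)C(CO[Si](C)(C)C(C)(C)C)=C2I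
F8 | step 16 | C13 tert-butyldimethylsilyl ether analogue of 21 (C13 acetate replaced by the silyl ether) | O[C@H]1C[C@@H](C)[C@@H](OC(C)=O)CC[C@@]2(C)O[C@H]2[C@H]2OC(=O)C(CO[Si](C)(C)C(C)(C)C)=C12
F9 | step 16 | C8 tiglate of F8 | C/C=C(\C)C(=O)O[C@H]1C[C@@H](C)[C@@H](OC(C)=O)CC[C@@]2(C)O[C@H]2[C@H]2OC(=O)C(CO[Si](C)(C)C(C)(C)C)=C12
F10 | step 16 | 13-O-deacetyl analogue of 22 (free C13 hydroxyl) | C/C=C(\C)C(=O)O[C@H]1C[C@@H](C)[C@@H](OC(C)=O)CC[C@@]2(C)O[C@H]2[C@H]2OC(=O)C(CO)=C12
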